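**Plan**

- Ring A is the 3-hydroxy-5-sulfooxyphenoxy ring. Ring B is the 2,6-dihydroxy-4-sulfooxyphenyl ring, numbered from its ether carbon C1.
- Retrosynthesis first removes the two sulfate esters (O on C4 of ring B, O on C5 of ring A) and three benzyl ethers. It then cuts ring B at C2–C3 and C4–C5, with C1–C2 as the bond that is opened and re-closed.
- The enabling feature: in ring B the C2 hydroxyl and the C4 oxygen are meta with C3–H between them. C2–OH is a ketene carbonyl, and C3–H/C4–O are a silyloxyalkyne. C1 (aryl ether), C6 (oxygen) and C5 (H) are C4, C3 and C2 of a cyclobutenone, so the crowded ether carbon is sp3 and already carries ring A before ring B exists.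
- Forward: ring A (bought as an arene) is differentiated as benzyl/silyl ether and turned into an aryloxyacetic acid. Its ketene and benzyl ethynyl ether give the four-membered ring. The benzannulation then builds ring B, followed by benzylation, desilylation, double sulfation and hydrogenolysis.
- Stereochemistry: the target has no stereocentre. The sp3 carbons of the four- and six-membered intermediates are racemic and are erased on aromatisation.

Key step: step 9

Assumption: the sulfate half-esters are written as free acids, as the target is drawn; in practice 28 and 29 would be handled as salts, and the acid form of 29 is released only at the end on a cold sulfonic acid resin.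

**Route**

Step 1
Reactants: 1 3,5-bis(benzyloxy)phenol
Product: 2 1,3-bis(benzyloxy)-5-(triisopropylsilyloxy)benzene
Conditions: TIPSCl, imidazole, DMF, rt
Reagents that add atoms: triisopropylsilyl chloride, CC(C)[Si](Cl)(C(C)C)C(C)C
Why: Imidazole-promoted O-silylation of the only free phenol should be clean (silyl ether formation).

Step 2
Reactants: 2 1,3-bis(benzyloxy)-5-(triisopropylsilyloxy)benzene
Product: 3 3-(benzyloxy)-5-(triisopropylsilyloxy)phenol
Conditions: H2 (1 atm, stopped after about 1 equiv), 10% Pd/C, EtOAc, rt; recovered 2 recycled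
Reagents that add atoms: none
Why: Catalytic hydrogenolysis of one of two equivalent benzyl aryl ethers is statistical, so stopping near half conversion should leave the mono-phenol as the main component while the silyl ether is inert.

Step 3
Reactants: 3 3-(benzyloxy)-5-(triisopropylsilyloxy)phenol; 4 allyl bromoacetate
Product: 5 allyl 2-[3-(benzyloxy)-5-(triisopropylsilyloxy)phenoxy]acetate
Conditions: K2CO3, acetone, rt
Reagents that add atoms: none
Why: Williamson etherification of a phenoxide with a reactive α-bromo ester should proceed at room temperature, where the bulky aryl silyl ether is not disturbed.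

Step 4
Reactants: 5 allyl 2-[3-(benzyloxy)-5-(triisopropylsilyloxy)phenoxy]acetate
Product: 6 2-[3-(benzyloxy)-5-(triisopropylsilyloxy)phenoxy]acetic acid
Conditions: Pd(PPh3)4 (cat.), morpholine, THF, rt; aq. citric acid work-up
Reagents that add atoms: none
Why: Tsuji–Trost cleavage of the allyl ester under neutral conditions frees the acid without the base that would attack the aryl silyl ether or the acid-derived cations that would alkylate the electron-rich ring.

Step 5
Reactants: 7 benzyl alcohol; 8 trichloroethylene
Product: 12 benzyl ethynyl ether, via benzyl (E)-1,2-dichlorovinyl ether 9 (not isolated), via benzyl chloroethynyl ether 10 (not isolated), via lithium 2-(benzyloxy)ethynide 11 (not isolated)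
Conditions: KH, THF, 0 °C; Cl2C=CHCl, −50 °C → rt; n-BuLi (2.5 equiv), −78 → −40 °C; MeOH, −78 °C; product kept cold
Reagents that add atoms: none
Why: Potassium benzyl oxide adds anti to dichloroacetylene formed in situ, and butyllithium then effects dehydrochlorination and lithium–chlorine exchange to the alkoxyacetylide, which methanol protonates (ynol ether synthesis by addition–elimination); the product is kept cold because benzyl alkynyl ethers rearrange sigmatropically on warming.

Step 6
Reactants: 6 2-[3-(benzyloxy)-5-(triisopropylsilyloxy)phenoxy]acetic acid; 12 benzyl ethynyl ether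
Product: 15 rac-3-(benzyloxy)-4-[3-(benzyloxy)-5-(triisopropylsilyloxy)phenoxy]cyclobut-2-en-1-one, via acid chloride 13 (not isolated), via aryloxyketene 14 (not isolated)
Conditions: Me2C=C(Cl)NMe2, CH2Cl2, 0 °C; then added slowly to 12 (2 equiv), Et3N, CH2Cl2, 0 °C → rt; chromatography on deactivated silica
Reagents that add atoms: none
Why: The α-chloroenamine gives the acid chloride without acid, triethylamine dehydrochlorinates it to the aryloxyketene, and a ketene–ynol ether [2+2] cycloaddition in which the alkyne CH carbon attacks the ketene carbonyl carbon should give the 3-alkoxycyclobutenone; slow addition into excess alkyne suppresses ketene dimerisation.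

Step 7
Reactants: 16 trimethylsilylacetylene
Product: 19 1-(triisopropylsilyloxy)-2-(trimethylsilyl)ethyne, via lithium (trimethylsilyl)ethynide 17 (not isolated), via lithium 2-(trimethylsilyl)ethynolate 18 (not isolated)
Conditions: n-BuLi, THF, −78 °C; t-BuOOLi (from t-BuOOH and LiN(SiMe3)2), −78 → 0 °C; TIPSOTf, −78 °C → rt
Reagents that add atoms: tert-butyl hydroperoxide, CC(C)(C)OO; triisopropylsilyl trifluoromethanesulfonate, CC(C)[Si](OS(=O)(=O)C(F)(F)F)(C(C)C)C(C)C
Why: Electrophilic oxygen transfer from lithium tert-butyl peroxide to the lithium acetylide gives the ynolate, which the bulky silyl triflate should capture on oxygen rather than carbon (acetylide oxidation, then ynolate O-silylation).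

Step 8
Reactants: 19 1-(triisopropylsilyloxy)-2-(trimethylsilyl)ethyne
Product: 20 (triisopropylsilyloxy)ethyne
Conditions: K2CO3 (cat.), MeOH, 0 °C, short contact; pentane extraction, used promptly
Reagents that add atoms: none
Why: Base-catalysed methanolysis should cleave the C(sp)–SiMe3 bond far faster than the hindered O–Si(i-Pr)3 bond (protodesilylation of an alkynylsilane), and the electron-rich ynol ether does not add methoxide.

Step 9
Reactants: 15 rac-3-(benzyloxy)-4-[3-(benzyloxy)-5-(triisopropylsilyloxy)phenoxy]cyclobut-2-en-1-one; 20 (triisopropylsilyloxy)ethyne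
Product: 25 3-(benzyloxy)-2-[3-(benzyloxy)-5-(triisopropylsilyloxy)phenoxy]-5-(triisopropylsilyloxy)phenol, via vinylketene 21 (not isolated), via vinylcyclobutenone 22 (not isolated), via dienylketene 23 (not isolated), via cyclohexadienone 24 (not isolated)
Conditions: 20 (2 equiv), PhMe, argon, sealed tube, 80 °C then 110 °C
Reagents that add atoms: none
Why: Thermal 4π electrocyclic opening of 15, with the C4 aryloxy group rotating outward, should give vinylketene 21, whose ketene C=C adds the ynol ether 20 in a [2+2] cycloaddition to the 4-vinylcyclobutenone 22; a second 4π opening gives dienylketene 23, thermal disrotatory 6π electrocyclisation joins the ketene carbon (C2 of ring B) to the aryloxy-bearing carbon (C1) to close ring B as dienone 24, and enolisation delivers phenol 25. This is the Danheiser benzannulation of a cyclobutenone with a silyloxyalkyne, the closest known reaction type, and the opening of 3-alkoxy-4-oxy-cyclobutenones at these temperatures is familiar from squarate-derived cyclobutenones. The new bonds are C2–C3 and C4–C5 of ring B (cycloaddition) and C1–C2 (electrocyclisation). The selectivity needed is the orientation of the ketene–alkyne cycloaddition, and the ynol ether polarisation secures it: the nucleophilic CH terminus bonds to the ketene carbonyl carbon, so the silyloxy carbon ends up para to the diaryl ether carbon and meta to the new hydroxyl. Outward rotation of the aryloxy donor places it on the outside of the triene terminus, which keeps ring A away from the ketene and leaves the 6π closure unhindered; the sp3 stereocentres of 15, 22 and 24 are racemic and vanish on aromatisation, so no stereocontrol is required. The three ring B oxygens should emerge as free hydroxyl (C2), benzyl ether (C6) and silyl ether (C4), the last on the carbon destined for sulfation.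

Step 10
Reactants: 25 3-(benzyloxy)-2-[3-(benzyloxy)-5-(triisopropylsilyloxy)phenoxy]-5-(triisopropylsilyloxy)phenol
Product: 26 1,3-bis(benzyloxy)-2-[3-(benzyloxy)-5-(triisopropylsilyloxy)phenoxy]-5-(triisopropylsilyloxy)benzene
Conditions: BnBr, K2CO3, acetone, 50 °C
Reagents that add atoms: benzyl bromide, BrCc1ccccc1
Why: Williamson benzylation of the single free phenol should be straightforward, and carbonate in acetone does not disturb the bulky aryl silyl ethers.

Step 11
Reactants: 26 1,3-bis(benzyloxy)-2-[3-(benzyloxy)-5-(triisopropylsilyloxy)phenoxy]-5-(triisopropylsilyloxy)benzene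
Product: 27 3-(benzyloxy)-5-[2,6-bis(benzyloxy)-4-hydroxyphenoxy]phenol
Conditions: Bu4NF, AcOH, THF, 0 °C, argon
Reagents that add atoms: none
Why: Fluoride cleaves both aryl silyl ethers (fluoride desilylation) while benzyl ethers are inert, and the acetic acid buffer keeps the electron-rich 4-aryloxyphenol from oxidising as its phenoxide.

Step 12
Reactants: 27 3-(benzyloxy)-5-[2,6-bis(benzyloxy)-4-hydroxyphenoxy]phenol
Product: 28 3-(benzyloxy)-5-[2,6-bis(benzyloxy)-4-(sulfooxy)phenoxy]phenyl hydrogen sulfate
Conditions: SO3·pyridine (excess), pyridine, 40 °C; then Dowex 50W (Na+ form) to remove pyridinium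
Reagents that add atoms: sulfur trioxide–pyridine complex, [O-]S(=O)(=O)[n+]1ccccc1
Why: O-sulfonation of the two free phenols by the sulfur trioxide–amine complex should give the bis(aryl sulfate) salt, the three benzyl ethers keeping the other hydroxyls blocked; pyridine is exchanged out because it would inhibit the palladium catalyst of the next step.

Step 13
Reactants: 28 3-(benzyloxy)-5-[2,6-bis(benzyloxy)-4-(sulfooxy)phenoxy]phenyl hydrogen sulfate
Product: 29 3-hydroxy-5-[2,6-dihydroxy-4-(sulfooxy)phenoxy]phenyl hydrogen sulfate (CNP0460023.0)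
Conditions: H2 (1 atm), 10% Pd/C, MeOH–H2O, rt; then Dowex 50W (H+ form), 0 °C, freeze-drying
Reagents that add atoms: none
Why: Hydrogenolysis over palladium should cleave the three benzyl ethers while aryl sulfate salts and the diaryl ether are inert under neutral conditions; brief cold contact with the acidic resin gives the acid form drawn, which should be kept cold or stored as its salt because aryl hydrogen sulfates hydrolyse under acid.

**Compound list**

1 | 3,5-bis(benzyloxy)phenol | Oc1cc(OCc2ccccc2)cc(OCc2ccccc2)c1 | starting material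
2 | 1,3-bis(benzyloxy)-5-(triisopropylsilyloxy)benzene | CC(C)[Si](Oc1cc(OCc2ccccc2)cc(OCc2ccccc2)c1)(C(C)C)C(C)C | intermediate
3 | 3-(benzyloxy)-5-(triisopropylsilyloxy)phenol | Oc1cc(OCc2ccccc2)cc(O[Si](C(C)C)(C(C)C)C(C)C)c1 | intermediate
4 | allyl bromoacetate | C=CCOC(=O)CBr | starting material
5 | allyl 2-[3-(benzyloxy)-5-(triisopropylsilyloxy)phenoxy]acetate | C=CCOC(=O)COc1cc(OCc2ccccc2)cc(O[Si](C(C)C)(C(C)C)C(C)C)c1 | intermediate
6 | 2-[3-(benzyloxy)-5-(triisopropylsilyloxy)phenoxy]acetic acid | OC(=O)COc1cc(OCc2ccccc2)cc(O[Si](C(C)C)(C(C)C)C(C)C)c1 | intermediate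
7 | benzyl alcohol | OCc1ccccc1 | starting material
8 | trichloroethylene | ClC=C(Cl)Cl | starting material
9 | benzyl (E)-1,2-dichlorovinyl ether | Cl/C=C(/Cl)OCc1ccccc1 | intermediate (not isolated)
10 | benzyl chloroethynyl ether | ClC#COCc1ccccc1 | intermediate (not isolated)
11 | lithium 2-(benzyloxy)ethynide | [Li+].[C-]#COCc1ccccc1 | intermediate (not isolated)
12 | benzyl ethynyl ether | C#COCc1ccccc1 | intermediate
13 | 2-[3-(benzyloxy)-5-(triisopropylsilyloxy)phenoxy]acetyl chloride | ClC(=O)COc1cc(OCc2ccccc2)cc(O[Si](C(C)C)(C(C)C)C(C)C)c1 | intermediate (not isolated)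
14 | 2-[3-(benzyloxy)-5-(triisopropylsilyloxy)phenoxy]ethen-1-one (aryloxyketene) | O=C=COc1cc(OCc2ccccc2)cc(O[Si](C(C)C)(C(C)C)C(C)C)c1 | intermediate (not isolated)
15 | rac-3-(benzyloxy)-4-[3-(benzyloxy)-5-(triisopropylsilyloxy)phenoxy]cyclobut-2-en-1-one | O=C1C=C(OCc2ccccc2)C1Oc3cc(OCc4ccccc4)cc(O[Si](C(C)C)(C(C)C)C(C)C)c3 | intermediate
16 | trimethylsilylacetylene | C#C[Si](C)(C)C | starting material
17 | lithium (trimethylsilyl)ethynide | [Li+].[C-]#C[Si](C)(C)C | intermediate (not isolated)
18 | lithium 2-(trimethylsilyl)ethynolate | [Li+].[O-]C#C[Si](C)(C)C | intermediate (not isolated)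
19 | 1-(triisopropylsilyloxy)-2-(trimethylsilyl)ethyne | C[Si](C)(C)C#CO[Si](C(C)C)(C(C)C)C(C)C | intermediate
20 | (triisopropylsilyloxy)ethyne | C#CO[Si](C(C)C)(C(C)C)C(C)C | intermediate
21 | (Z)-3-(benzyloxy)-4-[3-(benzyloxy)-5-(triisopropylsilyloxy)phenoxy]buta-1,3-dien-1-one (vinylketene) | O=C=C/C(OCc1ccccc1)=C/Oc1cc(OCc2ccccc2)cc(O[Si](C(C)C)(C(C)C)C(C)C)c1 | intermediate (not isolated)
22 | rac-4-{(Z)-1-(benzyloxy)-2-[3-(benzyloxy)-5-(triisopropylsilyloxy)phenoxy]ethenyl}-3-(triisopropylsilyloxy)cyclobut-2-en-1-one | O=C1C=C(O[Si](C(C)C)(C(C)C)C(C)C)C1/C(OCc2ccccc2)=C/Oc2cc(OCc3ccccc3)cc(O[Si](C(C)C)(C(C)C)C(C)C)c2 | intermediate (not isolated)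
23 | (3E,5Z)-5-(benzyloxy)-6-[3-(benzyloxy)-5-(triisopropylsilyloxy)phenoxy]-3-(triisopropylsilyloxy)hexa-1,3,5-trien-1-one (dienylketene) | O=C=C/C(O[Si](C(C)C)(C(C)C)C(C)C)=C\C(OCc1ccccc1)=C\Oc1cc(OCc2ccccc2)cc(O[Si](C(C)C)(C(C)C)C(C)C)c1 | intermediate (not isolated)
24 | rac-5-(benzyloxy)-6-[3-(benzyloxy)-5-(triisopropylsilyloxy)phenoxy]-3-(triisopropylsilyloxy)cyclohexa-2,4-dien-1-one | O=C1C=C(O[Si](C(C)C)(C(C)C)C(C)C)C=C(OCc2ccccc2)C1Oc3cc(OCc4ccccc4)cc(O[Si](C(C)C)(C(C)C)C(C)C)c3 | intermediate (not isolated)
25 | 3-(benzyloxy)-2-[3-(benzyloxy)-5-(triisopropylsilyloxy)phenoxy]-5-(triisopropylsilyloxy)phenol | Oc1cc(O[Si](C(C)C)(C(C)C)C(C)C)cc(OCc2ccccc2)c1Oc1cc(OCc2ccccc2)cc(O[Si](C(C)C)(C(C)C)C(C)C)c1 | intermediate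
26 | 1,3-bis(benzyloxy)-2-[3-(benzyloxy)-5-(triisopropylsilyloxy)phenoxy]-5-(triisopropylsilyloxy)benzene | CC(C)[Si](Oc1cc(OCc2ccccc2)cc(Oc2c(OCc3ccccc3)cc(O[Si](C(C)C)(C(C)C)C(C)C)cc2OCc2ccccc2)c1)(C(C)C)C(C)C | intermediate
27 | 3-(benzyloxy)-5-[2,6-bis(benzyloxy)-4-hydroxyphenoxy]phenol | Oc1cc(OCc2ccccc2)cc(Oc2c(OCc3ccccc3)cc(O)cc2OCc2ccccc2)c1 | intermediate
28 | 3-(benzyloxy)-5-[2,6-bis(benzyloxy)-4-(sulfooxy)phenoxy]phenyl hydrogen sulfate | O=S(=O)(O)Oc1cc(OCc2ccccc2)cc(Oc2c(OCc3ccccc3)cc(OS(=O)(=O)O)cc2OCc2ccccc2)c1 | intermediate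
29 | 3-hydroxy-5-[2,6-dihydroxy-4-(sulfooxy)phenoxy]phenyl hydrogen sulfate (CNP0460023.0) | O=S(=O)(O)Oc1cc(O)cc(Oc2c(O)cc(OS(=O)(=O)O)cc2O)c1 | target

**Step count**

Total step count: 13.
Longest linear sequence: 10 steps (steps 1, 2, 3, 4, 6, 9, 10, 11, 12, 13).

**Steps most likely to fail**

Step 9. The cyclobutenone may reclose or decompose faster than its vinylketene is intercepted. The silyloxyalkyne may also isomerise by oxygen-to-carbon silyl shift to a silylketene before it is consumed, so the cascade stalls before ring B closes. The fallback gives up the annulation and makes the diaryl ether by cross-coupling; it sets out from 2 and 3 and rejoins the route at 26. Bromination of 2 with N-bromosuccinimide in MeCN at 0 °C is expected at the carbon para to the silyloxy group and flanked by the two benzyloxy groups, because the triisopropylsilyl group shields its own ortho positions, giving 1,3-bis(benzyloxy)-2-bromo-5-(triisopropylsilyloxy)benzene F1. Buchwald–Hartwig etherification of F1 with phenol 3 (Pd(OAc)2, di-tert-butyl(2',4',6'-triisopropylbiphenyl-2-yl)phosphine, K3PO4, toluene, 100 °C) should then give 26 directly. This detour forms the ether bond at a doubly ortho-substituted carbon, which is why it is the second choice, but it needs neither 15 nor 20.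

Step 8. Methanolysis may not stop at the carbon–silicon bond: the oxygen–silicon bond may also be cleaved, or the small, volatile parent ynol ether may be lost or oligomerise on isolation. The fallback leaves the trimethylsilyl group on the alkyne and removes it after the arene is built; it sets out from 19 (with 15) and rejoins at 25. Heating 15 with 19 under the conditions of step 9 should give, with the same orientation, 3-(benzyloxy)-2-[3-(benzyloxy)-5-(triisopropylsilyloxy)phenoxy]-5-(triisopropylsilyloxy)-6-(trimethylsilyl)phenol F2. Ipso-protodesilylation of this very electron-rich arylsilane with CF3CO2H in CH2Cl2 at 0 °C then gives 25, the aryl silyl ethers and benzyl ethers being stable to brief acid.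

Step 12. Double sulfation may stop at the mono-sulfate, and sulfate may be lost during aqueous isolation of a very polar salt that cannot be chromatographed on silica; residual pyridine and sulfur species would also slow the following hydrogenolysis. The fallback installs the sulfates as neutral, chromatographable diesters; it sets out from 27 and rejoins at 29. Treatment of 27 with 2,2,2-trichloroethyl chlorosulfate, Et3N and 4-(dimethylamino)pyridine in THF should give 3-(benzyloxy)-5-{2,6-bis(benzyloxy)-4-[(2,2,2-trichloroethoxy)sulfonyloxy]phenoxy}phenyl 2,2,2-trichloroethyl sulfate F3. Transfer hydrogenolysis (10% Pd/C, HCO2NH4, MeOH, rt) then removes the trichloroethyl groups and the three benzyl ethers in one operation to give 29 as its ammonium salt, converted to the acid form as in step 13.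

**Further compounds**

F1 | step 9 | 1,3-bis(benzyloxy)-2-bromo-5-(triisopropylsilyloxy)benzene | Brc1c(OCc2ccccc2)cc(O[Si](C(C)C)(C(C)C)C(C)C)cc1OCc1ccccc1
F2 | step 8 | 3-(benzyloxy)-2-[3-(benzyloxy)-5-(triisopropylsilyloxy)phenoxy]-5-(triisopropylsilyloxy)-6-(trimethylsilyl)phenol | Oc1c([Si](C)(C)C)c(O[Si](C(C)C)(C(C)C)C(C)C)cc(OCc2ccccc2)c1Oc1cc(OCc2ccccc2)cc(O[Si](C(C)C)(C(C)C)C(C)C)c1
F3 | step 12 | 3-(benzyloxy)-5-{2,6-bis(benzyloxy)-4-[(2,2,2-trichloroethoxy)sulfonyloxy]phenoxy}phenyl 2,2,2-trichloroethyl sulfate | ClC(Cl)(Cl)COS(=O)(=O)Oc1cc(OCc2ccccc2)cc(Oc2c(OCc3ccccc3)cc(OS(=O)(=O)OCC(Cl)(Cl)Cl)cc2OCc2ccccc2)c1
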